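The earlier runs and the new flask come from a simulation for substances that don't exist; noise was put on by code.

It is easy to take the charge of the limiting reagent for the yield of a flask, and I nearly did so with cedar.

| flask | substrate | activator | remark | time |
|---|---|---|---|---|
| beta | 0.065 M | 0.50 M | run made earlier |  |
| eta | 0.42 M | 0.50 M | run made earlier |  |
| gamma | 0.50 M | 0.39 M | run made earlier |  |
| ash | 0.15 M | 2.00 M |  | 25 min |
| maple | 0.12 M | 0.120 M |  | 25 min |
| alder | 0.50 M | 0.500 M |  | 25 min |
| oak | 0.50 M | 2.00 M |  | 25 min |
| cedar | 0.50 M | 0.300 M |  | 25 min |

| run | time / min | ring / % |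
|---|---|---|
| beta | 4.00 | 92 |
| beta | 8.00 | 101 |
| beta | 12.0 | 99 |
| beta | 15.0 | 98 |
| beta | 20.0 | 95 |
| beta | 25.0 | 97 |
| eta | 1.50 | 50 |
| eta | 5.00 | 84 |
| eta | 8.00 | 84 |
| eta | 15.0 | 84 |
| eta | 20.0 | 87 |
| eta | 25.0 | 84 |
| gamma | 5.00 | 67 |
| gamma | 10.0 | 66 |
| gamma | 15.0 | 66 |
| gamma | 20.0 | 65 |
| gamma | 25.0 | 63 |

(each reading ± 2 percentage points)

- the flasks by amount of ring, in percent of the substrate charged, highest first, at 25 min (ash / maple / alder / oak / cedar)
- the same order at 5.0 min (ash / maple / alder / oak / cedar)
- the amount of ring, in percent of the substrate charged of the flask you put first, at 25 min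
- the amount of ring, in percent of the substrate charged of the flask you put last, at 25 min

- the analysis behind the earlier runs scatters by 2 percentage points, standard deviation
- a reading or a percentage of ring counts all its forms, free or not

Cedar held 0.300 M of activator against 0.50 M of substrate, so I set the zero of my scale at one ring per activator, which gave cedar 60.0%. The gamma run objected. Its activator allowed 78.0% of ring, but its readings stayed near 65.4%. In gamma, the activator charged minus the mean ring found came to 0.0630 M, and I made this amount W, the activator charged less the ring found, my measure of the loss. It carried the scatter of 2 percentage points in each reading.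

But how was W to be carried across to cedar? Kept as a fixed share of the activator, it gave cedar 50.3%; kept as a fixed amount, 47.4%. I doubted the share. Beta and eta had the same activator, 0.50 M, yet ring fell from 97% to 84% as substrate rose from 0.065 M to 0.42 M, so the loss seemed to follow the substrate. Cedar had gamma's substrate, and I committed to the fixed amount, 47.4%.

The forecast gave ash > oak > alder > maple > cedar at 25 min and ash > oak > alder > cedar > maple at 5.0 min, with 99% for ash and 54.5% for cedar, ranged from 50% to 58%, and called cedar “activator-limited”. My figure for cedar stood below that range.

The simulation gave ash > oak > maple > alder > cedar at 25 min and ash > oak > alder > maple > cedar at 5.0 min, with 99.0% for ash and 46.1% for cedar.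

    substrate + activator → activated form (k = 0.153 M⁻¹ s⁻¹)
    activated form → ring (k = 0.0129 s⁻¹)
    substrate + activated form → open dimer (k = 0.0195 M⁻¹ s⁻¹)
    crystals ⇌ ring, rate k4*(cs4 - [ring]) while solid is left; crystals form when [ring] > cs4 (solubility = 17.0 mM, k = 0.129 s⁻¹)

Each open dimer holds one activator and two substrates. In cedar, with activator at 0%, W came to 0.0697 M against gamma's 0.0630 M, and the open dimer amounted to 0.0697 M. The main reason for cedar's low figure was the shrinking supply of activator: with that supply kept from shrinking, cedar stood at 86.2% instead of 46.1%. The passing of substrate and activated form into open dimer was a part of it: without that step, cedar stood at 60.0%. In the further flask, like cedar but with 2.0 M of substrate, open dimer put W at 0.213 M, 3.38 times gamma's, which left 4.35% of ring; that flask stood at 4.37%.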